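**Retrosynthetic overview**
- Last step: the two phenols are released from aryl acetates that are carried in from the purchased fragments.
- The dihydrofuran ring is the only ring made (both benzene rings and the cinnamoyl unit are bought). It is closed last at C3–C3a, in the same flask in which the ester C–O bond is made: 4-acetoxycinnamic acid adds to a terminal alkyne and the aryl radical cyclises onto the resulting enol ester, which sets C3 (trans).
- Key disconnection: the O1–C2 ether bond, made by copper-catalysed enantioconvergent propargylic etherification of an ortho-iodophenol with a racemic propargylic acetate, which sets C2 (R).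
- The iodophenol comes from dihydroconiferyl alcohol by iodination; the propargylic acetate comes from vanillin acetate by ethynyl Grignard addition and acetylation.

Assumption: (S,S)-Ph-pybox is taken to give the (R)-ether in step 3; this is checked on the first run (chiral HPLC, optical data), and if the sense is opposite the (R,R)-ligand is used with no other change.

**Step 1**
Reactants: 1 4-(3-hydroxypropyl)-2-methoxyphenol (dihydroconiferyl alcohol)
Product: 2 4-(3-hydroxypropyl)-2-iodo-6-methoxyphenol
Conditions: I2 (1.05 equiv), NaHCO3, THF/H2O, 0 °C → rt; aq. Na2S2O3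
Reagents that add atoms: iodine, II
Why: Electrophilic aromatic iodination of the phenoxide goes to the only free position ortho to the phenolic oxygen (para is blocked by the side chain); the aliphatic hydroxyl is inert and no stereocentre is involved.

**Step 2**
Reactants: 3 4-formyl-2-methoxyphenyl acetate (vanillin acetate)
Product: 5 rac-4-(1-acetoxyprop-2-yn-1-yl)-2-methoxyphenyl acetate, via bromomagnesium alkoxide 4 (not isolated)
Conditions: HC≡CMgBr (1.2 equiv), THF, −78 → −30 °C; then Ac2O (2.5 equiv), DMAP (cat.), −30 °C → rt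
Reagents that add atoms: ethynylmagnesium bromide, C#C[Mg]Br; acetic anhydride, CC(=O)OC(C)=O
Why: Grignard addition to the aldehyde at low temperature is much faster than attack on the aryl acetate, and the in-flask O-acetylation also re-acetylates any phenoxide set free; the product is left racemic because step 3 is enantioconvergent.

**Step 3**
Reactants: 2 4-(3-hydroxypropyl)-2-iodo-6-methoxyphenol; 5 rac-4-(1-acetoxyprop-2-yn-1-yl)-2-methoxyphenyl acetate
Product: 6 4-{(1R)-1-[4-(3-hydroxypropyl)-2-iodo-6-methoxyphenoxy]prop-2-yn-1-yl}-2-methoxyphenyl acetate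
Conditions: (CuOTf)2·C6H6 (2.5 mol%), (S,S)-Ph-pybox (6 mol%), i-Pr2NEt (1.2 equiv), toluene/t-AmOH 3:1, −10 °C
Reagents that add atoms: none
Why: Copper-catalysed enantioselective propargylic etherification: the copper acetylide of 5 loses acetate to a planar copper allenylidene (both enantiomers of 5 converge), and the pybox ligand exposes one face of the γ-carbon to the ammonium phenoxide of 2, which forms the O1–C2 bond and sets C2 as R. The phenoxide, not the neutral primary alcohol or the bulky solvent alcohol, is the competent nucleophile, and C-alkylation is blocked because all ortho and para carbons of 2 are substituted.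

**Step 4**
Reactants: 6 4-{(1R)-1-[4-(3-hydroxypropyl)-2-iodo-6-methoxyphenoxy]prop-2-yn-1-yl}-2-methoxyphenyl acetate; 7 (E)-3-(4-acetoxyphenyl)prop-2-enoic acid (4-acetoxycinnamic acid)
Product: 9 [(2R,3S)-2-(4-acetoxy-3-methoxyphenyl)-5-(3-hydroxypropyl)-7-methoxy-2,3-dihydro-1-benzofuran-3-yl]methyl (E)-3-(4-acetoxyphenyl)prop-2-enoate, via (Z)-enol ester 8 (not isolated)
Conditions: 7 (1.05 equiv), Ru(2-methylallyl)2(dppb) (2 mol%; dppb = Ph2P(CH2)4PPh2), toluene, 65 °C; then dilute to 0.02 M, (Me3Si)3SiH (1.3 equiv), AIBN (0.2 equiv), 80 °C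
Reagents that add atoms: none
Why: Proposed new method: a one-flask relay that has not been reported, in which (a) a divalent ruthenium carboxylate turns the terminal alkyne of 6 into a ruthenium vinylidene, the carboxylate of 7 attacks its electrophilic α-carbon and protonolysis releases the anti-Markovnikov (Z)-enol ester 8 (this makes the ester C–O bond at the terminal carbon; base-free neutral conditions are chosen so that the propargylic aryloxy group does not ionise and no acetyl migrates to the free alcohol), and (b) (Me3Si)3Si• abstracts iodine, the aryl radical closes 5-exo-trig onto the enol-ester carbon remote from oxygen (about 10^9 s−1, far faster than H transfer from the silane) and the α-acyloxy radical then takes H from the silane to give the CH2–O–acyl group; C3 is set in the C–C bond-forming event, because 1,3-allylic strain with the Z-acyloxy group holds the C2–H in the alkene plane so that the new CH(OCOR) carbon ends up anti to the C2 aryl group (2,3-trans, 3S) while C2 is untouched; the closest known reaction types are ruthenium-catalysed anti-Markovnikov addition of carboxylic acids to 1-alkynes (to my knowledge not shown on α-aryloxy propargylic ethers) and stannane- or silane-mediated 5-exo aryl-radical cyclisation onto enol ethers and enamides (to my knowledge not shown with an enol ester of a cinnamic acid as acceptor).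

**Step 5**
Reactants: 9 [(2R,3S)-2-(4-acetoxy-3-methoxyphenyl)-5-(3-hydroxypropyl)-7-methoxy-2,3-dihydro-1-benzofuran-3-yl]methyl (E)-3-(4-acetoxyphenyl)prop-2-enoate
Product: 10 [(2R,3S)-2-(4-hydroxy-3-methoxyphenyl)-5-(3-hydroxypropyl)-7-methoxy-2,3-dihydro-1-benzofuran-3-yl]methyl (E)-3-(4-hydroxyphenyl)prop-2-enoate (CNP0202924.1)
Conditions: pyrrolidine (6 equiv), THF, 0 °C → rt, 30 min; aq. NH4Cl
Reagents that add atoms: none
Why: Chemoselective aminolysis of the two activated aryl acetates by pyrrolidine; the alkyl cinnamate ester, the E-alkene, the benzylic ether and both stereocentres are untouched.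

**Compound list**
1 | 4-(3-hydroxypropyl)-2-methoxyphenol (dihydroconiferyl alcohol) | COc1cc(CCCO)ccc1O | starting material
2 | 4-(3-hydroxypropyl)-2-iodo-6-methoxyphenol | COc1cc(CCCO)cc(I)c1O | intermediate
3 | 4-formyl-2-methoxyphenyl acetate (vanillin acetate) | COc1cc(C=O)ccc1OC(C)=O | starting material
4 | bromomagnesium 1-(4-acetoxy-3-methoxyphenyl)prop-2-yn-1-olate, racemic (not isolated) | C#CC(O[Mg]Br)c1ccc(OC(C)=O)c(OC)c1 | intermediate
5 | rac-4-(1-acetoxyprop-2-yn-1-yl)-2-methoxyphenyl acetate | C#CC(OC(C)=O)c1ccc(OC(C)=O)c(OC)c1 | intermediate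
6 | 4-{(1R)-1-[4-(3-hydroxypropyl)-2-iodo-6-methoxyphenoxy]prop-2-yn-1-yl}-2-methoxyphenyl acetate | C#C[C@@H](Oc1c(I)cc(CCCO)cc1OC)c1ccc(OC(C)=O)c(OC)c1 | intermediate
7 | (E)-3-(4-acetoxyphenyl)prop-2-enoic acid | CC(=O)Oc1ccc(/C=C/C(=O)O)cc1 | starting material
8 | (1Z,3R)-3-(4-acetoxy-3-methoxyphenyl)-3-[4-(3-hydroxypropyl)-2-iodo-6-methoxyphenoxy]prop-1-en-1-yl (E)-3-(4-acetoxyphenyl)prop-2-enoate (not isolated) | CC(=O)Oc1ccc(/C=C/C(=O)O/C=C\[C@@H](Oc2c(I)cc(CCCO)cc2OC)c2ccc(OC(C)=O)c(OC)c2)cc1 | intermediate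
9 | [(2R,3S)-2-(4-acetoxy-3-methoxyphenyl)-5-(3-hydroxypropyl)-7-methoxy-2,3-dihydro-1-benzofuran-3-yl]methyl (E)-3-(4-acetoxyphenyl)prop-2-enoate | COc1cc([C@@H]2Oc3c(OC)cc(CCCO)cc3[C@H]2COC(=O)/C=C/c2ccc(OC(C)=O)cc2)ccc1OC(C)=O | intermediate
10 | [(2R,3S)-2-(4-hydroxy-3-methoxyphenyl)-5-(3-hydroxypropyl)-7-methoxy-2,3-dihydro-1-benzofuran-3-yl]methyl (E)-3-(4-hydroxyphenyl)prop-2-enoate | COc1cc([C@@H]2Oc3c(OC)cc(CCCO)cc3[C@H]2COC(=O)/C=C/c2ccc(O)cc2)ccc1O | target

**Step count**
Total steps: 5. Longest linear sequence: 4 steps (3 → 5 → 6 → 9 → 10, or equally 1 → 2 → 6 → 9 → 10).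

**Three steps most likely to fail**

Step 4 (the proposed new step). The risks are ionisation of the propargylic aryloxy group at the ruthenium vinylidene stage (loss of ee), interference of ruthenium residues or the cinnamate C=C with the silyl radical chain, and a lower trans:cis ratio if the enol ester is not cleanly Z. The fallback uses known chemistry only, sets out from 6 and comes back at 9. Semi-hydrogenation (H2, Pd/CaCO3 poisoned with Pb(OAc)2, quinoline) gives 4-{(1R)-1-[4-(3-hydroxypropyl)-2-iodo-6-methoxyphenoxy]prop-2-en-1-yl}-2-methoxyphenyl acetate F1. Aryl-radical 5-exo cyclisation with nitroxide trapping (Bu3SnH, TEMPO, toluene, 70 °C) gives the trans alkoxyamine F2, separated from the minor cis isomer. TBDPSCl/imidazole protects the propanol as silyl ether F3. Zn dust in AcOH/H2O/THF cleaves the N–O bond to the primary alcohol F4. Esterification with 7 (EDC·HCl, DMAP) gives the cinnamate F5, and HF·pyridine removes the silyl group to return 9.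

Step 3. The risks are that the 2,6-disubstituted phenoxide of 2 adds slowly or with low ee to the copper allenylidene, and that the primary alcohol competes. The fallback is a Mitsunobu inversion; it sets out from 2 and 3 and comes back at 6. TBSCl/imidazole on 2 gives 4-{3-[(tert-butyldimethylsilyl)oxy]propyl}-2-iodo-6-methoxyphenol F6. Addition of trimethylsilylacetylene to 3 with Me2Zn and the ProPhenol ligand enantiomer that gives the R carbinol provides 4-[(1R)-1-hydroxy-3-(trimethylsilyl)prop-2-yn-1-yl]-2-methoxyphenyl acetate F7. The Mitsunobu reaction (PPh3, DIAD, THF) joins F6 and F7 with inversion to the (S)-configured silylated ether F8 (the descriptor changes because the silylalkynyl group outranks the aryl group; the spatial arrangement is that of 6). Bu4NF buffered with AcOH removes both silyl groups and returns 6.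

Step 2. The risks are competing attack of the Grignard reagent on the aryl acetate and lability of the benzylic propargylic acetate. The fallback is a masked-acetylene route; it sets out from 3 and comes back at 5. Me3SiC≡CLi (from trimethylsilylacetylene and n-BuLi) at −78 °C, where the aryl ester is inert, followed by Ac2O gives rac-4-[1-acetoxy-3-(trimethylsilyl)prop-2-yn-1-yl]-2-methoxyphenyl acetate F9. AgNO3 (10 mol%) in aqueous acetone removes the C-silyl group and returns 5.

**Further compounds**
F1 | step 4 | 4-{(1R)-1-[4-(3-hydroxypropyl)-2-iodo-6-methoxyphenoxy]prop-2-en-1-yl}-2-methoxyphenyl acetate | C=C[C@@H](Oc1c(I)cc(CCCO)cc1OC)c1ccc(OC(C)=O)c(OC)c1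
F2 | step 4 | 4-[(2R,3S)-5-(3-hydroxypropyl)-7-methoxy-3-{[(2,2,6,6-tetramethylpiperidin-1-yl)oxy]methyl}-2,3-dihydro-1-benzofuran-2-yl]-2-methoxyphenyl acetate | COc1cc([C@@H]2Oc3c(OC)cc(CCCO)cc3[C@H]2CON2C(C)(C)CCCC2(C)C)ccc1OC(C)=O
F3 | step 4 | 4-[(2R,3S)-5-{3-[(tert-butyldiphenylsilyl)oxy]propyl}-7-methoxy-3-{[(2,2,6,6-tetramethylpiperidin-1-yl)oxy]methyl}-2,3-dihydro-1-benzofuran-2-yl]-2-methoxyphenyl acetate | COc1cc([C@@H]2Oc3c(OC)cc(CCCO[Si](c4ccccc4)(c4ccccc4)C(C)(C)C)cc3[C@H]2CON2C(C)(C)CCCC2(C)C)ccc1OC(C)=O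
F4 | step 4 | 4-[(2R,3S)-5-{3-[(tert-butyldiphenylsilyl)oxy]propyl}-3-(hydroxymethyl)-7-methoxy-2,3-dihydro-1-benzofuran-2-yl]-2-methoxyphenyl acetate | COc1cc([C@@H]2Oc3c(OC)cc(CCCO[Si](c4ccccc4)(c4ccccc4)C(C)(C)C)cc3[C@H]2CO)ccc1OC(C)=O
F5 | step 4 | [(2R,3S)-2-(4-acetoxy-3-methoxyphenyl)-5-{3-[(tert-butyldiphenylsilyl)oxy]propyl}-7-methoxy-2,3-dihydro-1-benzofuran-3-yl]methyl (E)-3-(4-acetoxyphenyl)prop-2-enoate | COc1cc([C@@H]2Oc3c(OC)cc(CCCO[Si](c4ccccc4)(c4ccccc4)C(C)(C)C)cc3[C@H]2COC(=O)/C=C/c2ccc(OC(C)=O)cc2)ccc1OC(C)=O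
F6 | step 3 | 4-{3-[(tert-butyldimethylsilyl)oxy]propyl}-2-iodo-6-methoxyphenol | COc1cc(CCCO[Si](C)(C)C(C)(C)C)cc(I)c1O
F7 | step 3 | 4-[(1R)-1-hydroxy-3-(trimethylsilyl)prop-2-yn-1-yl]-2-methoxyphenyl acetate | C[Si](C)(C)C#C[C@H](O)c1ccc(OC(C)=O)c(OC)c1
F8 | step 3 | 4-[(1S)-1-(4-{3-[(tert-butyldimethylsilyl)oxy]propyl}-2-iodo-6-methoxyphenoxy)-3-(trimethylsilyl)prop-2-yn-1-yl]-2-methoxyphenyl acetate | C[Si](C)(C)C#C[C@@H](Oc1c(I)cc(CCCO[Si](C)(C)C(C)(C)C)cc1OC)c1ccc(OC(C)=O)c(OC)c1
F9 | step 2 | rac-4-[1-acetoxy-3-(trimethylsilyl)prop-2-yn-1-yl]-2-methoxyphenyl acetate | C[Si](C)(C)C#CC(OC(C)=O)c1ccc(OC(C)=O)c(OC)c1
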